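You take over zeta and its neighbour beta, which differ in the charge of partner, 2.00 equiv against 4.00 equiv.

    substrate ⇌ open intermediate (K1 = 2.2, k1 = 0.12 s⁻¹)
    partner → second intermediate (k2 = 0.032 s⁻¹)
    open intermediate + second intermediate → target (k3 = 0.30 M⁻¹ s⁻¹)
    2 open intermediate → homo product (k4 = 0.20 M⁻¹ s⁻¹)
    crystals ⇌ target, rate k5*(cs5 - [target]) while solid is left; crystals form when [target] > cs5 (cs5 = 6.9 mM, k5 = 0.17 s⁻¹)
    partner + target ⇌ idle adduct, settled at all times (K6 = 520 M⁻¹)

common to all: substrate 0.020 M; time 4.0 min

| charge | partner |
|---|---|
| zeta | 2.00 equiv |
| beta | 4.00 equiv |

1. which of the two there is more of at the end, counted by the substrate in each, zeta (target / homo product)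
2. which of the two there is more of at the end, counted by the substrate in each, beta (target / homo product)
3. target at the end, in percent of the substrate charged, zeta
4. target at the end, in percent of the substrate charged, beta

Here is what is in the flask. Substrate and open intermediate balance with a relaxation half-life of 0.0662 min, faster than partner turns into second intermediate (half-life 0.36 min), and that half-life is shorter than the 4.0 min run. So I reckon substrate and open intermediate as one pool, 68.8% of it open, and I set [second intermediate] at the partner charge.

Zeta gives 2.18 and beta 4.36 for the selectivity factor, the substrate going to target per substrate going to homo product, with the pool at its charge; [substrate] cancels from it.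

Now work with the fraction left. Leaving out the homo step, the pool falls pseudo-first-order, so at the end I expect 13.8% left in zeta and 1.91% in beta. Of what has gone, the factor gives target: 59.1% in zeta, 79.8% in beta, with target ahead in zeta and target ahead in beta.

Do not dilute: at fixed equivalents and time the reckoned factor stays, but the pool's clock runs on [substrate]. Count crystals and idle adduct as target, not the dissolved target alone. The solubility limit makes no difference to the end target, crystals and idle adduct counted, in zeta or beta.

The forecast puts target ahead in zeta and target in beta, at 56% and 78%, lower than my figures, holding that “doubling the partner shortens that window”.

Zeta ends with 57.8% target and 23.3% homo product, beta with 79.5% and 15.0%. Target over homo product stands at 2.47 in zeta and 5.31 in beta, higher than the factors. One more flask, like zeta but with 0.0080 M of substrate, keeps the reckoned factor, 2.18, and ends with 2.32 for target over homo product. Its reckoned pool left is 45.3%, which gives 37.5% target. That flask ended holding 14% substrate and 29.9% open intermediate, with 39.2% target.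

The constants are those of an exercise; no experiment stands behind them.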